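**Retrosynthetic overview** (C1 = lactone carbonyl, C35 = carbon bearing the ring oxygen, C36–C40 = side chain)
- The plan rests on the C17 and C21 carbinols of the 36-membered lactone ring (C1–C35 plus O), which are 1,5-related across the C18–C19–C20 methylenes; each is the carbinol of a terminal epoxide and C19 is supplied by a dithiane.
- The macrolactone is the only ring and is closed last, at C3–C4, by B-alkyl Suzuki–Miyaura coupling of the C4=C5 alkene with a C35 (Z)-3-iodobut-2-enoate.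
- The C5–C40 chain comes from a one-flask union of west epoxide 12 (C5–C18), silyl dithiane 37 (C19) and east epoxide 34 (C20–C40), forming C18–C19 and C19–C20; C19 is then reduced to CH2.
- Both epoxides are grown by Brown allylation/silylation, with alkene cleavage for 1,3-diols and hydroformylation for 1,5-diols, and finished by methylene transfer and hydrolytic kinetic resolution; C35/C36 come from Sharpless epoxidation and Me3Al opening.

Key step: step 33

Remarks: TBS = tert-butyldimethylsilyl, PMB = 4-methoxybenzyl, salen = N,N′-bis(3,5-di-tert-butylsalicylidene)cyclohexane-1,2-diaminato; locants are target locants, and the CIP descriptor quoted for an intermediate is that of the compound itself, so it can differ from the target descriptor at the same carbon without any spatial change.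
Assumption: aldehyde 1 and both enantiomers of Ipc2B(allyl) (1 M in pentane) are taken as purchased.

**West epoxide (C5–C18)**

Step 1
Reactants: 1 3-(PMB-oxy)propanal
Product: 2 C5–C10 homoallylic alcohol (7R)
Conditions: (+)-Ipc2B(allyl) (from (−)-α-pinene), Et2O, −100 °C; NaOH, H2O2 work-up
Reagents that add atoms: (+)-B-allyldiisopinocampheylborane, C=CCB([C@H]1C[C@H]2C[C@@H]([C@@H]1C)C2(C)C)[C@H]1C[C@H]2C[C@@H]([C@@H]1C)C2(C)C
Why: Brown asymmetric allylboration through a chair six-membered transition state; the reagent adds allyl to the Re face of the aldehyde and so sets C7.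

Step 2
Reactants: 2 C5–C10 homoallylic alcohol
Product: 3 C5–C10 alkene, 7-OTBS (7R)
Conditions: TBSCl, imidazole, DMF, rt
Reagents that add atoms: tert-butyldimethylsilyl chloride, CC(C)(C)[Si](C)(C)Cl
Why: Standard silylation of a secondary alcohol; it protects C7–OH before the alkene is cleaved.

Step 3
Reactants: 3 C5–C10 alkene
Product: 4 C5–C9 aldehyde, 7-OTBS (7S)
Conditions: OsO4 (2 mol%), NaIO4, 2,6-lutidine, dioxane/H2O, rt
Reagents that add atoms: sodium periodate, [Na+].[O-]I(=O)(=O)=O (oxygen relayed through catalytic osmium tetroxide, O=[Os](=O)(=O)=O)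
Why: Lemieux–Johnson dihydroxylation/glycol cleavage of the terminal alkene; chosen over ozone so that the electron-rich PMB ring is not attacked.

Step 4
Reactants: 4 C5–C9 aldehyde
Product: 5 C5–C12 homoallylic alcohol, 7-OTBS, 9-OH (7S,9R)
Conditions: (+)-Ipc2B(allyl), Et2O, −100 °C; NaOH, H2O2 work-up
Reagents that add atoms: (+)-B-allyldiisopinocampheylborane, C=CCB([C@H]1C[C@H]2C[C@@H]([C@@H]1C)C2(C)C)[C@H]1C[C@H]2C[C@@H]([C@@H]1C)C2(C)C
Why: Brown allylboration under reagent control (Re-face addition) should set C9 syn to C7, overriding the weak bias of the β-silyloxy aldehyde.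

Step 5
Reactants: 5 C5–C12 homoallylic alcohol
Product: 6 C5–C12 alkene, 7,9-bis-OTBS (7S,9R)
Conditions: TBSCl, imidazole, DMF, rt
Reagents that add atoms: tert-butyldimethylsilyl chloride, CC(C)(C)[Si](C)(C)Cl
Why: Standard silylation; protects C9–OH.

Step 6
Reactants: 6 C5–C12 alkene
Product: 7 C5–C13 aldehyde, 7,9-bis-OTBS (7S,9R)
Conditions: Rh(CO)2(acac) (1 mol%), BIPHEPHOS (2 mol%), CO/H2 (1:1, 10 bar), THF, 60 °C
Reagents that add atoms: carbon monoxide, [C-]#[O+]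
Why: Linear-selective rhodium-catalysed hydroformylation of a terminal alkene; the bulky bisphosphite directs formylation to the terminal carbon, placing the C13 aldehyde three methylenes from C9.

Step 7
Reactants: 7 C5–C13 aldehyde
Product: 8 C5–C16 homoallylic alcohol, 13-OH (7S,9R,13R)
Conditions: (−)-Ipc2B(allyl) (from (+)-α-pinene), Et2O, −100 °C; NaOH, H2O2 work-up
Reagents that add atoms: (−)-B-allyldiisopinocampheylborane, C=CCB([C@@H]1C[C@@H]2C[C@H]([C@H]1C)C2(C)C)[C@@H]1C[C@@H]2C[C@H]([C@H]1C)C2(C)C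
Why: Brown allylboration; with no nearby stereocentre, Si-face addition under pure reagent control sets C13.

Step 8
Reactants: 8 C5–C16 homoallylic alcohol
Product: 9 C5–C16 alkene, 7,9,13-tris-OTBS (7S,9R,13R)
Conditions: TBSCl, imidazole, DMF, rt
Reagents that add atoms: tert-butyldimethylsilyl chloride, CC(C)(C)[Si](C)(C)Cl
Why: Standard silylation; protects C13–OH.

Step 9
Reactants: 9 C5–C16 alkene
Product: 10 C5–C17 aldehyde (7S,9R,13R)
Conditions: Rh(CO)2(acac) (1 mol%), BIPHEPHOS (2 mol%), CO/H2 (1:1, 10 bar), THF, 60 °C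
Reagents that add atoms: carbon monoxide, [C-]#[O+]
Why: Linear-selective rhodium-catalysed hydroformylation, as in step 6; gives the C17 aldehyde.

Step 10
Reactants: 10 C5–C17 aldehyde
Product: 11 C5–C18 terminal epoxide, about 1:1 at C17 (7S,9R,13S,17RS)
Conditions: Me3S+ I−, n-BuLi, THF, −10 °C → rt
Reagents that add atoms: trimethylsulfonium iodide, C[S+](C)C.[I-]
Why: Corey–Chaykovsky methylene transfer from dimethylsulfonium methylide; C17 forms without control and is resolved in the next step.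

Step 11
Reactants: 11 C5–C18 epoxide mixture
Product: 12 west epoxide (7S,9R,13S,17R)
Conditions: (R,R)-(salen)Co(OAc) (2 mol%), H2O (0.55 equiv), THF, 0 °C → rt
Reagents that add atoms: none
Why: Jacobsen hydrolytic kinetic resolution; the catalyst should hydrolyse the (17S)-epoxide to its diol and leave the (17R)-epoxide, which is separated by chromatography.

**East epoxide (C20–C40)**

Step 12
Reactants: 13 (E)-hept-2-en-1-ol
Product: 14 [(2R,3R)-3-butyloxiran-2-yl]methanol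
Conditions: Ti(OiPr)4 (5 mol%), D-(−)-diethyl tartrate (6 mol%), t-BuOOH, 4 Å MS, CH2Cl2, −20 °C
Reagents that add atoms: tert-butyl hydroperoxide, CC(C)(C)OO
Why: Sharpless asymmetric epoxidation; the D-(−)-tartrate catalyst delivers oxygen to the face that gives the (2R,3R)-epoxy alcohol (future C35 and C36).

Step 13
Reactants: 14 epoxy alcohol
Product: 15 (2S,3S)-3-methylheptane-1,2-diol
Conditions: Me3Al (3 equiv), hexane/CH2Cl2, 0 °C → rt
Reagents that add atoms: trimethylaluminium, C[Al](C)C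
Why: Aluminium-alkoxide-directed opening of the 2,3-epoxy alcohol at C3 with inversion; this sets C36 with the methyl anti to the C35 oxygen.

Step 14
Reactants: 15 3-methylheptane-1,2-diol
Product: 17 (2S)-2-[(2S)-hexan-2-yl]oxirane, via primary monotosylate 16 (not isolated)
Conditions: NaH (2.2 equiv), 1-(p-toluenesulfonyl)imidazole, THF, 0 °C → rt
Reagents that add atoms: none
Why: Selective sulfonylation of the primary hydroxyl followed by intramolecular Williamson closure; the C35–O bond is not broken, so configuration is retained.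

Step 15
Reactants: 17 C34–C40 epoxide
Product: 18 (4R,5S)-5-methylnon-1-en-4-ol (C32–C40; 35R,36S)
Conditions: vinylMgBr, CuI (10 mol%), THF, −40 → −20 °C
Reagents that add atoms: vinylmagnesium bromide, C=C[Mg]Br
Why: Copper-catalysed Grignard SN2 opening at the unsubstituted epoxide carbon; no stereocentre is touched.

Step 16
Reactants: 18 C32–C40 homoallylic alcohol
Product: 19 C32–C40 alkene, 35-OPMB (35R,36S)
Conditions: NaH, PMBCl, Bu4NI (cat.), DMF, 0 °C → rt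
Reagents that add atoms: 4-methoxybenzyl chloride, COc1ccc(CCl)cc1
Why: Williamson etherification; the PMB ether marks C35 as the one hydroxyl to be released later for acylation.

Step 17
Reactants: 19 C32–C40 alkene
Product: 20 C33–C40 aldehyde, 35-OPMB (35R,36S)
Conditions: OsO4 (2 mol%), NaIO4, 2,6-lutidine, dioxane/H2O, rt
Reagents that add atoms: sodium periodate, [Na+].[O-]I(=O)(=O)=O (oxygen relayed through catalytic osmium tetroxide, O=[Os](=O)(=O)=O)
Why: Lemieux–Johnson cleavage of the terminal alkene; the PMB ring is spared.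

Step 18
Reactants: 20 C33–C40 aldehyde
Product: 21 C30–C40 homoallylic alcohol, 33-OH (33R,35R,36S)
Conditions: (+)-Ipc2B(allyl), Et2O, −100 °C; NaOH, H2O2 work-up
Reagents that add atoms: (+)-B-allyldiisopinocampheylborane, C=CCB([C@H]1C[C@H]2C[C@@H]([C@@H]1C)C2(C)C)[C@H]1C[C@H]2C[C@@H]([C@@H]1C)C2(C)C
Why: Brown allylboration under reagent control (Re-face addition) should set C33 syn to the C35 ether.

Step 19
Reactants: 21 C30–C40 homoallylic alcohol
Product: 22 C30–C40 alkene, 33-OTBS (33R,35R,36S)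
Conditions: TBSCl, imidazole, DMF, rt
Reagents that add atoms: tert-butyldimethylsilyl chloride, CC(C)(C)[Si](C)(C)Cl
Why: Standard silylation; protects C33–OH.

Step 20
Reactants: 22 C30–C40 alkene
Product: 23 C29–C40 aldehyde (33R,35R,36S)
Conditions: Rh(CO)2(acac) (1 mol%), BIPHEPHOS (2 mol%), CO/H2 (1:1, 10 bar), THF, 60 °C
Reagents that add atoms: carbon monoxide, [C-]#[O+]
Why: Linear-selective rhodium-catalysed hydroformylation; gives the C29 aldehyde three methylenes from C33.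

Step 21
Reactants: 23 C29–C40 aldehyde
Product: 24 C26–C40 homoallylic alcohol, 29-OH (29S,33R,35R,36S)
Conditions: (+)-Ipc2B(allyl), Et2O, −100 °C; NaOH, H2O2 work-up
Reagents that add atoms: (+)-B-allyldiisopinocampheylborane, C=CCB([C@H]1C[C@H]2C[C@@H]([C@@H]1C)C2(C)C)[C@H]1C[C@H]2C[C@@H]([C@@H]1C)C2(C)C
Why: Brown allylboration; Re-face addition under pure reagent control sets C29.

Step 22
Reactants: 24 C26–C40 homoallylic alcohol
Product: 25 C26–C40 alkene, 29,33-bis-OTBS (29S,33R,35R,36S)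
Conditions: TBSCl, imidazole, DMF, rt
Reagents that add atoms: tert-butyldimethylsilyl chloride, CC(C)(C)[Si](C)(C)Cl
Why: Standard silylation; protects C29–OH.

Step 23
Reactants: 25 C26–C40 alkene
Product: 26 C27–C40 aldehyde (29S,33R,35R,36S)
Conditions: OsO4 (2 mol%), NaIO4, 2,6-lutidine, dioxane/H2O, rt
Reagents that add atoms: sodium periodate, [Na+].[O-]I(=O)(=O)=O (oxygen relayed through catalytic osmium tetroxide, O=[Os](=O)(=O)=O)
Why: Lemieux–Johnson cleavage of the terminal alkene to the C27 aldehyde.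

Step 24
Reactants: 26 C27–C40 aldehyde
Product: 27 C24–C40 homoallylic alcohol, 27-OH (27S,29S,33R,35R,36S)
Conditions: (−)-Ipc2B(allyl), Et2O, −100 °C; NaOH, H2O2 work-up
Reagents that add atoms: (−)-B-allyldiisopinocampheylborane, C=CCB([C@@H]1C[C@@H]2C[C@H]([C@H]1C)C2(C)C)[C@@H]1C[C@@H]2C[C@H]([C@H]1C)C2(C)C
Why: Brown allylboration; Si-face addition under reagent control should set C27 anti to the C29 silyl ether.

Step 25
Reactants: 27 C24–C40 homoallylic alcohol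
Product: 28 C24–C40 alkene, 27,29,33-tris-OTBS (27S,29S,33R,35R,36S)
Conditions: TBSCl, imidazole, DMF, rt
Reagents that add atoms: tert-butyldimethylsilyl chloride, CC(C)(C)[Si](C)(C)Cl
Why: Standard silylation; protects C27–OH.

Step 26
Reactants: 28 C24–C40 alkene
Product: 29 C25–C40 aldehyde (27R,29S,33R,35R,36S)
Conditions: OsO4 (2 mol%), NaIO4, 2,6-lutidine, dioxane/H2O, rt
Reagents that add atoms: sodium periodate, [Na+].[O-]I(=O)(=O)=O (oxygen relayed through catalytic osmium tetroxide, O=[Os](=O)(=O)=O)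
Why: Lemieux–Johnson cleavage of the terminal alkene to the C25 aldehyde.

Step 27
Reactants: 29 C25–C40 aldehyde
Product: 30 C22–C40 homoallylic alcohol, 25-OH (25S,27S,29S,33R,35R,36S)
Conditions: (−)-Ipc2B(allyl), Et2O, −100 °C; NaOH, H2O2 work-up
Reagents that add atoms: (−)-B-allyldiisopinocampheylborane, C=CCB([C@@H]1C[C@@H]2C[C@H]([C@H]1C)C2(C)C)[C@@H]1C[C@@H]2C[C@H]([C@H]1C)C2(C)C
Why: Brown allylboration; Si-face addition under reagent control should set C25 syn to C27.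

Step 28
Reactants: 30 C22–C40 homoallylic alcohol
Product: 31 C22–C40 alkene, 25,27,29,33-tetrakis-OTBS (25S,27R,29S,33R,35R,36S)
Conditions: TBSCl, imidazole, DMF, rt
Reagents that add atoms: tert-butyldimethylsilyl chloride, CC(C)(C)[Si](C)(C)Cl
Why: Standard silylation; protects C25–OH.

Step 29
Reactants: 31 C22–C40 alkene
Product: 32 C21–C40 aldehyde (25S,27R,29S,33R,35R,36S)
Conditions: Rh(CO)2(acac) (1 mol%), BIPHEPHOS (2 mol%), CO/H2 (1:1, 10 bar), THF, 60 °C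
Reagents that add atoms: carbon monoxide, [C-]#[O+]
Why: Linear-selective rhodium-catalysed hydroformylation; gives the C21 aldehyde.

Step 30
Reactants: 32 C21–C40 aldehyde
Product: 33 C20–C40 terminal epoxide, about 1:1 at C21 (21RS,25S,27S,29S,33R,35R,36S)
Conditions: Me3S+ I−, n-BuLi, THF, −10 °C → rt
Reagents that add atoms: trimethylsulfonium iodide, C[S+](C)C.[I-]
Why: Corey–Chaykovsky methylene transfer; C21 forms without control and is resolved in the next step.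

Step 31
Reactants: 33 C20–C40 epoxide mixture
Product: 34 east epoxide (21S,25S,27S,29S,33R,35R,36S)
Conditions: (S,S)-(salen)Co(OAc) (2 mol%), H2O (0.55 equiv), THF, 0 °C → rt
Reagents that add atoms: none
Why: Jacobsen hydrolytic kinetic resolution; the catalyst should hydrolyse the (21R)-epoxide to its diol and leave the (21S)-epoxide, which is separated by chromatography.

**Linchpin and union**

Step 32
Reactants: 35 1,3-dithiane
Product: 37 2-(tert-butyldimethylsilyl)-1,3-dithiane, via 2-lithio-1,3-dithiane 36 (not isolated)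
Conditions: n-BuLi, THF, −30 °C; TBSCl, −78 °C → rt
Reagents that add atoms: tert-butyldimethylsilyl chloride, CC(C)(C)[Si](C)(C)Cl
Why: Deprotonation of the dithiane C2–H and C-silylation of the sulfur-stabilised carbanion.

Step 33
Reactants: 37 2-(tert-butyldimethylsilyl)-1,3-dithiane; 12 west epoxide; 34 east epoxide
Product: 41 C5–C40 chain with C19 dithiane, 17-OTBS and free 21-OH, via lithiated silyl dithiane 38 (not isolated), via C17 lithium alkoxide 39 (not isolated), via C19 dithianyl carbanion 40 (not isolated)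
Conditions: 37, t-BuLi, Et2O, −78 → −45 °C; 12, Et2O, −78 → −25 °C; then 34, HMPA, THF, −78 → 0 °C; NH4Cl (aq)
Reagents that add atoms: none
Why: t-BuLi deprotonates 37 to 38, which opens 12 by SN2 attack at the unsubstituted C18 in ether to give alkoxide 39; this alkoxide is stable in ether, and only when HMPA arrives with 34 does the 1,4-Brook rearrangement (silicon from C19 to the C17 oxygen through a pentacoordinate siliconate) occur, unmasking carbanion 40, which opens 34 at C20. The closest known reaction type is the solvent-controlled three-component linchpin coupling of 2-silyl-1,3-dithiane anions with two different terminal epoxides (anion relay chemistry). No ring is closed and no stereocentre is created: C17 and C21 are carried in by the resolved epoxides and stay intact because both openings occur at CH2. The selectivities needed are the order of the two electrophiles and the site of epoxide opening; the first is secured by the solvent gate on silyl migration, which opens only after 12 is consumed, and the second by both epoxides being monosubstituted. The step leaves C17 silylated and C21 as the free alcohol.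

**Endgame**

Step 34
Reactants: 41 C5–C40 dithiane alcohol
Product: 42 C5–C40 dithiane, nine OTBS (C7, C9, C13, C17, C21, C25, C27, C29, C33), 5- and 35-OPMB
Conditions: TBSOTf, 2,6-lutidine, CH2Cl2, −78 → 0 °C
Reagents that add atoms: tert-butyldimethylsilyl trifluoromethanesulfonate, CC(C)(C)[Si](C)(C)OS(=O)(=O)C(F)(F)F
Why: Silylation with the triflate, needed for the hindered C21 hydroxyl next to the quaternary dithiane carbon.

Step 35
Reactants: 42 C5–C40 dithiane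
Product: 43 C5–C40 chain with C19 methylene, nine OTBS, 5- and 35-OPMB
Conditions: Raney nickel (W-2), EtOH, rt → 60 °C
Reagents that add atoms: none
Why: Reductive desulfurisation of the thioketal on the nickel surface turns C19 into CH2; the substrate has no alkene, and any incidental loss of a PMB group is harmless because both are removed next.

Step 36
Reactants: 43 C5–C40 bis-PMB ether
Product: 44 C5–C40 5,35-diol, nine OTBS
Conditions: DDQ, CH2Cl2/pH 7 buffer, 0 °C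
Reagents that add atoms: none
Why: Oxidative PMB cleavage by hydride abstraction at the electron-rich benzylic position and hydrolysis; silyl ethers are untouched.

Step 37
Reactants: 44 5,35-diol
Product: 45 C5 aldehyde with free 35-OH
Conditions: TEMPO (0.2 equiv), PhI(OAc)2, CH2Cl2, rt
Reagents that add atoms: none
Why: Oxoammonium-mediated oxidation, which is selective for the primary C5 alcohol over the hindered secondary C35 alcohol.

Step 38
Reactants: 45 C5 aldehyde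
Product: 46 C4=C5 terminal alkene with free 35-OH
Conditions: Ph3PCH3 Br, KHMDS (excess), THF, −78 → 0 °C
Reagents that add atoms: methyltriphenylphosphonium bromide, C[P+](c1ccccc1)(c1ccccc1)c1ccccc1.[Br-]
Why: Wittig methylenation adds C4; excess ylide covers the free C35 hydroxyl and low temperature limits β-elimination of the C7 silyl ether.

Step 39
Reactants: 47 but-2-ynoic acid
Product: 48 (Z)-3-iodobut-2-enoic acid
Conditions: NaI, AcOH, 110 °C
Reagents that add atoms: sodium iodide, [Na+].[I-]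
Why: Conjugate anti-hydroiodination of the ynoic acid places iodine cis to the carboxyl, the geometry needed for the 2Z alkene.

Step 40
Reactants: 46 C4=C5 alkene with free 35-OH; 48 (Z)-3-iodobut-2-enoic acid
Product: 50 C35 (Z)-3-iodobut-2-enoate, via mixed anhydride 49 (not isolated)
Conditions: 48, 2,4,6-Cl3C6H2COCl, Et3N, THF, 0 °C; then 46, DMAP, toluene, rt
Reagents that add atoms: none
Why: Yamaguchi esterification through the mixed anhydride acylates the hindered C35 hydroxyl, the only free hydroxyl in 46.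

Step 41
Reactants: 50 C35 (Z)-3-iodobut-2-enoate
Product: 52 nona-TBS 36-membered macrolactone, via B-alkyl-9-BBN borane 51 (not isolated)
Conditions: 9-BBN-H, THF, rt; then slow addition to PdCl2(dppf) (20 mol%), AsPh3, Cs2CO3, DMF/THF/H2O, 50 °C, 1 mM
Reagents that add atoms: none
Why: Anti-Markovnikov hydroboration of the terminal alkene puts boron on C4, and intramolecular B-alkyl Suzuki–Miyaura coupling with the vinyl iodide forms C3–C4 with retention of the Z geometry; high dilution favours ring closure.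

Step 42
Reactants: 52 nona-TBS macrolactone
Product: 53 CNP0126363.4
Conditions: HF·pyridine, pyridine, THF, 0 °C → rt
Reagents that add atoms: none
Why: Fluoride-mediated global desilylation under buffered acidic conditions, chosen over basic fluoride to avoid acyl migration from C35 to the syn C33 hydroxyl or isomerisation of the enoate.

**Compound list**

1 | 3-[(4-methoxybenzyl)oxy]propanal | O=CCCOCc1ccc(OC)cc1 | starting material
2 | (3R)-1-(PMB-oxy)hex-5-en-3-ol (C5–C10; 7R) | C=CC[C@@H](O)CCOCc1ccc(OC)cc1 | intermediate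
3 | TBS ether of 2 (7R) | C=CC[C@@H](O[Si](C)(C)C(C)(C)C)CCOCc1ccc(OC)cc1 | intermediate
4 | (3S)-3-(TBS-oxy)-5-(PMB-oxy)pentanal (C5–C9; 7S) | O=CC[C@@H](O[Si](C)(C)C(C)(C)C)CCOCc1ccc(OC)cc1 | intermediate
5 | C5–C12 homoallylic alcohol, 9-OH, 7-OTBS, 5-OPMB (7S,9R) | C=CC[C@@H](O)C[C@@H](O[Si](C)(C)C(C)(C)C)CCOCc1ccc(OC)cc1 | intermediate
6 | C5–C12 alkene, 7,9-bis-OTBS (7S,9R) | C=CC[C@@H](O[Si](C)(C)C(C)(C)C)C[C@@H](O[Si](C)(C)C(C)(C)C)CCOCc1ccc(OC)cc1 | intermediate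
7 | C5–C13 aldehyde, 7,9-bis-OTBS (7S,9R) | O=CCCC[C@@H](O[Si](C)(C)C(C)(C)C)C[C@@H](O[Si](C)(C)C(C)(C)C)CCOCc1ccc(OC)cc1 | intermediate
8 | C5–C16 homoallylic alcohol, 13-OH (7S,9R,13R) | C=CC[C@H](O)CCC[C@@H](O[Si](C)(C)C(C)(C)C)C[C@@H](O[Si](C)(C)C(C)(C)C)CCOCc1ccc(OC)cc1 | intermediate
9 | C5–C16 alkene, 7,9,13-tris-OTBS (7S,9R,13R) | C=CC[C@H](O[Si](C)(C)C(C)(C)C)CCC[C@@H](O[Si](C)(C)C(C)(C)C)C[C@@H](O[Si](C)(C)C(C)(C)C)CCOCc1ccc(OC)cc1 | intermediate
10 | C5–C17 aldehyde, 7,9,13-tris-OTBS (7S,9R,13R) | O=CCCC[C@H](O[Si](C)(C)C(C)(C)C)CCC[C@@H](O[Si](C)(C)C(C)(C)C)C[C@@H](O[Si](C)(C)C(C)(C)C)CCOCc1ccc(OC)cc1 | intermediate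
11 | C5–C18 17,18-epoxide, both C17 epimers (7S,9R,13S,17RS) | C1OC1CCC[C@H](O[Si](C)(C)C(C)(C)C)CCC[C@@H](O[Si](C)(C)C(C)(C)C)C[C@@H](O[Si](C)(C)C(C)(C)C)CCOCc1ccc(OC)cc1 | intermediate
12 | west epoxide, C5–C18 (7S,9R,13S,17R) | C1O[C@@H]1CCC[C@H](O[Si](C)(C)C(C)(C)C)CCC[C@@H](O[Si](C)(C)C(C)(C)C)C[C@@H](O[Si](C)(C)C(C)(C)C)CCOCc1ccc(OC)cc1 | intermediate
13 | (E)-hept-2-en-1-ol | CCCC/C=C/CO | starting material
14 | [(2R,3R)-3-butyloxiran-2-yl]methanol | CCCC[C@H]1O[C@@H]1CO | intermediate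
15 | (2S,3S)-3-methylheptane-1,2-diol | CCCC[C@H](C)[C@H](O)CO | intermediate
16 | (2S,3S)-2-hydroxy-3-methylheptyl 4-methylbenzenesulfonate | CCCC[C@H](C)[C@H](O)COS(=O)(=O)c1ccc(C)cc1 | intermediate
17 | (2S)-2-[(2S)-hexan-2-yl]oxirane (C34–C40) | CCCC[C@H](C)[C@H]1CO1 | intermediate
18 | (4R,5S)-5-methylnon-1-en-4-ol (C32–C40; 35R,36S) | CCCC[C@H](C)[C@H](O)CC=C | intermediate
19 | PMB ether of 18 (35R,36S) | CCCC[C@H](C)[C@H](OCc1ccc(OC)cc1)CC=C | intermediate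
20 | (3R,4S)-3-(PMB-oxy)-4-methyloctanal (C33–C40) | CCCC[C@H](C)[C@H](OCc1ccc(OC)cc1)CC=O | intermediate
21 | C30–C40 homoallylic alcohol, 33-OH, 35-OPMB (33R,35R,36S) | CCCC[C@H](C)[C@H](OCc1ccc(OC)cc1)C[C@H](O)CC=C | intermediate
22 | C30–C40 alkene, 33-OTBS (33R,35R,36S) | CCCC[C@H](C)[C@H](OCc1ccc(OC)cc1)C[C@H](O[Si](C)(C)C(C)(C)C)CC=C | intermediate
23 | C29–C40 aldehyde (33R,35R,36S) | CCCC[C@H](C)[C@H](OCc1ccc(OC)cc1)C[C@H](O[Si](C)(C)C(C)(C)C)CCCC=O | intermediate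
24 | C26–C40 homoallylic alcohol, 29-OH (29S,33R,35R,36S) | CCCC[C@H](C)[C@H](OCc1ccc(OC)cc1)C[C@H](O[Si](C)(C)C(C)(C)C)CCC[C@H](O)CC=C | intermediate
25 | C26–C40 alkene, 29,33-bis-OTBS (29S,33R,35R,36S) | CCCC[C@H](C)[C@H](OCc1ccc(OC)cc1)C[C@H](O[Si](C)(C)C(C)(C)C)CCC[C@H](O[Si](C)(C)C(C)(C)C)CC=C | intermediate
26 | C27–C40 aldehyde (29S,33R,35R,36S) | CCCC[C@H](C)[C@H](OCc1ccc(OC)cc1)C[C@H](O[Si](C)(C)C(C)(C)C)CCC[C@H](O[Si](C)(C)C(C)(C)C)CC=O | intermediate
27 | C24–C40 homoallylic alcohol, 27-OH (27S,29S,33R,35R,36S) | CCCC[C@H](C)[C@H](OCc1ccc(OC)cc1)C[C@H](O[Si](C)(C)C(C)(C)C)CCC[C@H](O[Si](C)(C)C(C)(C)C)C[C@@H](O)CC=C | intermediate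
28 | C24–C40 alkene, 27,29,33-tris-OTBS (27S,29S,33R,35R,36S) | CCCC[C@H](C)[C@H](OCc1ccc(OC)cc1)C[C@H](O[Si](C)(C)C(C)(C)C)CCC[C@H](O[Si](C)(C)C(C)(C)C)C[C@@H](O[Si](C)(C)C(C)(C)C)CC=C | intermediate
29 | C25–C40 aldehyde (27R,29S,33R,35R,36S) | CCCC[C@H](C)[C@H](OCc1ccc(OC)cc1)C[C@H](O[Si](C)(C)C(C)(C)C)CCC[C@H](O[Si](C)(C)C(C)(C)C)C[C@@H](O[Si](C)(C)C(C)(C)C)CC=O | intermediate
30 | C22–C40 homoallylic alcohol, 25-OH (25S,27S,29S,33R,35R,36S) | CCCC[C@H](C)[C@H](OCc1ccc(OC)cc1)C[C@H](O[Si](C)(C)C(C)(C)C)CCC[C@H](O[Si](C)(C)C(C)(C)C)C[C@@H](O[Si](C)(C)C(C)(C)C)C[C@@H](O)CC=C | intermediate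
31 | C22–C40 alkene, 25,27,29,33-tetrakis-OTBS (25S,27R,29S,33R,35R,36S) | CCCC[C@H](C)[C@H](OCc1ccc(OC)cc1)C[C@H](O[Si](C)(C)C(C)(C)C)CCC[C@H](O[Si](C)(C)C(C)(C)C)C[C@@H](O[Si](C)(C)C(C)(C)C)C[C@@H](O[Si](C)(C)C(C)(C)C)CC=C | intermediate
32 | C21–C40 aldehyde (25S,27R,29S,33R,35R,36S) | CCCC[C@H](C)[C@H](OCc1ccc(OC)cc1)C[C@H](O[Si](C)(C)C(C)(C)C)CCC[C@H](O[Si](C)(C)C(C)(C)C)C[C@@H](O[Si](C)(C)C(C)(C)C)C[C@@H](O[Si](C)(C)C(C)(C)C)CCCC=O | intermediate
33 | C20–C40 20,21-epoxide, both C21 epimers (21RS,25S,27S,29S,33R,35R,36S) | CCCC[C@H](C)[C@H](OCc1ccc(OC)cc1)C[C@H](O[Si](C)(C)C(C)(C)C)CCC[C@H](O[Si](C)(C)C(C)(C)C)C[C@@H](O[Si](C)(C)C(C)(C)C)C[C@@H](O[Si](C)(C)C(C)(C)C)CCCC1CO1 | intermediate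
34 | east epoxide, C20–C40 (21S,25S,27S,29S,33R,35R,36S) | CCCC[C@H](C)[C@H](OCc1ccc(OC)cc1)C[C@H](O[Si](C)(C)C(C)(C)C)CCC[C@H](O[Si](C)(C)C(C)(C)C)C[C@@H](O[Si](C)(C)C(C)(C)C)C[C@@H](O[Si](C)(C)C(C)(C)C)CCC[C@H]1CO1 | intermediate
35 | 1,3-dithiane | C1CSCSC1 | starting material
36 | 2-lithio-1,3-dithiane | [Li]C1SCCCS1 | intermediate
37 | 2-(tert-butyldimethylsilyl)-1,3-dithiane | CC(C)(C)[Si](C)(C)C1SCCCS1 | intermediate
38 | 2-lithio-2-(tert-butyldimethylsilyl)-1,3-dithiane | [Li]C1([Si](C)(C)C(C)(C)C)SCCCS1 | intermediate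
39 | C5–C19 lithium C17 alkoxide with 2-silyl dithiane at C19 | CC(C)(C)[Si](C)(C)C1(SCCCS1)C[C@H](O[Li])CCC[C@H](O[Si](C)(C)C(C)(C)C)CCC[C@@H](O[Si](C)(C)C(C)(C)C)C[C@@H](O[Si](C)(C)C(C)(C)C)CCOCc1ccc(OC)cc1 | intermediate
40 | C5–C19 C19-lithio dithiane with 17-OTBS | [Li]C1(SCCCS1)C[C@H](O[Si](C)(C)C(C)(C)C)CCC[C@H](O[Si](C)(C)C(C)(C)C)CCC[C@@H](O[Si](C)(C)C(C)(C)C)C[C@@H](O[Si](C)(C)C(C)(C)C)CCOCc1ccc(OC)cc1 | intermediate
41 | C5–C40 chain, C19 1,3-dithiane, 21-OH, 17-OTBS, OTBS at C7, C9, C13, C25, C27, C29, C33, OPMB at C5 and C35 (7S,9R,13R,17R,21S,25S,27S,29S,33R,35R,36S) | CCCC[C@H](C)[C@H](OCc1ccc(OC)cc1)C[C@H](O[Si](C)(C)C(C)(C)C)CCC[C@H](O[Si](C)(C)C(C)(C)C)C[C@@H](O[Si](C)(C)C(C)(C)C)C[C@@H](O[Si](C)(C)C(C)(C)C)CCC[C@H](O)CC1(SCCCS1)C[C@H](O[Si](C)(C)C(C)(C)C)CCC[C@H](O[Si](C)(C)C(C)(C)C)CCC[C@@H](O[Si](C)(C)C(C)(C)C)C[C@@H](O[Si](C)(C)C(C)(C)C)CCOCc1ccc(OC)cc1 | intermediate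
42 | 21-TBS ether of 41 (7S,9R,13R,17R,21S,25S,27R,29S,33R,35R,36S) | CCCC[C@H](C)[C@H](OCc1ccc(OC)cc1)C[C@H](O[Si](C)(C)C(C)(C)C)CCC[C@H](O[Si](C)(C)C(C)(C)C)C[C@@H](O[Si](C)(C)C(C)(C)C)C[C@@H](O[Si](C)(C)C(C)(C)C)CCC[C@H](O[Si](C)(C)C(C)(C)C)CC1(SCCCS1)C[C@H](O[Si](C)(C)C(C)(C)C)CCC[C@H](O[Si](C)(C)C(C)(C)C)CCC[C@@H](O[Si](C)(C)C(C)(C)C)C[C@@H](O[Si](C)(C)C(C)(C)C)CCOCc1ccc(OC)cc1 | intermediate
43 | C5–C40 chain, C19 methylene, nine OTBS, 5,35-bis-OPMB (7S,9R,13S,17R,21R,25S,27S,29S,33R,35R,36S) | CCCC[C@H](C)[C@H](OCc1ccc(OC)cc1)C[C@H](O[Si](C)(C)C(C)(C)C)CCC[C@H](O[Si](C)(C)C(C)(C)C)C[C@@H](O[Si](C)(C)C(C)(C)C)C[C@@H](O[Si](C)(C)C(C)(C)C)CCC[C@H](O[Si](C)(C)C(C)(C)C)CCC[C@H](O[Si](C)(C)C(C)(C)C)CCC[C@H](O[Si](C)(C)C(C)(C)C)CCC[C@@H](O[Si](C)(C)C(C)(C)C)C[C@@H](O[Si](C)(C)C(C)(C)C)CCOCc1ccc(OC)cc1 | intermediate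
44 | C5–C40 5,35-diol, nine OTBS (7S,9R,13S,17R,21R,25S,27S,29S,33R,35R,36S) | CCCC[C@H](C)[C@H](O)C[C@H](O[Si](C)(C)C(C)(C)C)CCC[C@H](O[Si](C)(C)C(C)(C)C)C[C@@H](O[Si](C)(C)C(C)(C)C)C[C@@H](O[Si](C)(C)C(C)(C)C)CCC[C@H](O[Si](C)(C)C(C)(C)C)CCC[C@H](O[Si](C)(C)C(C)(C)C)CCC[C@H](O[Si](C)(C)C(C)(C)C)CCC[C@@H](O[Si](C)(C)C(C)(C)C)C[C@@H](O[Si](C)(C)C(C)(C)C)CCO | intermediate
45 | C5 aldehyde, 35-OH, nine OTBS (7R,9R,13S,17S,21R,25S,27S,29S,33R,35R,36S) | CCCC[C@H](C)[C@H](O)C[C@H](O[Si](C)(C)C(C)(C)C)CCC[C@H](O[Si](C)(C)C(C)(C)C)C[C@@H](O[Si](C)(C)C(C)(C)C)C[C@@H](O[Si](C)(C)C(C)(C)C)CCC[C@H](O[Si](C)(C)C(C)(C)C)CCC[C@H](O[Si](C)(C)C(C)(C)C)CCC[C@H](O[Si](C)(C)C(C)(C)C)CCC[C@@H](O[Si](C)(C)C(C)(C)C)C[C@@H](O[Si](C)(C)C(C)(C)C)CC=O | intermediate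
46 | C4–C40 terminal alkene (C4=C5), 35-OH, nine OTBS (7S,9R,13S,17R,21R,25S,27S,29S,33R,35R,36S) | CCCC[C@H](C)[C@H](O)C[C@H](O[Si](C)(C)C(C)(C)C)CCC[C@H](O[Si](C)(C)C(C)(C)C)C[C@@H](O[Si](C)(C)C(C)(C)C)C[C@@H](O[Si](C)(C)C(C)(C)C)CCC[C@H](O[Si](C)(C)C(C)(C)C)CCC[C@H](O[Si](C)(C)C(C)(C)C)CCC[C@H](O[Si](C)(C)C(C)(C)C)CCC[C@@H](O[Si](C)(C)C(C)(C)C)C[C@@H](O[Si](C)(C)C(C)(C)C)CC=C | intermediate
47 | but-2-ynoic acid | CC#CC(=O)O | starting material
48 | (Z)-3-iodobut-2-enoic acid | C/C(I)=C/C(=O)O | intermediate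
49 | (Z)-3-iodobut-2-enoic 2,4,6-trichlorobenzoic anhydride | C/C(I)=C/C(=O)OC(=O)c1c(Cl)cc(Cl)cc1Cl | intermediate
50 | C35 (Z)-3-iodobut-2-enoate of 46 (7S,9R,13S,17R,21R,25S,27S,29S,33R,35R,36S) | CCCC[C@H](C)[C@H](OC(=O)/C=C(/C)I)C[C@H](O[Si](C)(C)C(C)(C)C)CCC[C@H](O[Si](C)(C)C(C)(C)C)C[C@@H](O[Si](C)(C)C(C)(C)C)C[C@@H](O[Si](C)(C)C(C)(C)C)CCC[C@H](O[Si](C)(C)C(C)(C)C)CCC[C@H](O[Si](C)(C)C(C)(C)C)CCC[C@H](O[Si](C)(C)C(C)(C)C)CCC[C@@H](O[Si](C)(C)C(C)(C)C)C[C@@H](O[Si](C)(C)C(C)(C)C)CC=C | intermediate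
51 | C4 B-alkyl-9-borabicyclo[3.3.1]nonane derived from 50 | CCCC[C@H](C)[C@H](OC(=O)/C=C(/C)I)C[C@H](O[Si](C)(C)C(C)(C)C)CCC[C@H](O[Si](C)(C)C(C)(C)C)C[C@@H](O[Si](C)(C)C(C)(C)C)C[C@@H](O[Si](C)(C)C(C)(C)C)CCC[C@H](O[Si](C)(C)C(C)(C)C)CCC[C@H](O[Si](C)(C)C(C)(C)C)CCC[C@H](O[Si](C)(C)C(C)(C)C)CCC[C@@H](O[Si](C)(C)C(C)(C)C)C[C@@H](O[Si](C)(C)C(C)(C)C)CCCB1C2CCCC1CCC2 | intermediate
52 | nona-TBS ether of the target macrolactone (2Z,7S,9R,13S,17R,21R,25S,27S,29S,33R,35R,36S) | CCCC[C@H](C)[C@H]1C[C@H](O[Si](C)(C)C(C)(C)C)CCC[C@H](O[Si](C)(C)C(C)(C)C)C[C@@H](O[Si](C)(C)C(C)(C)C)C[C@@H](O[Si](C)(C)C(C)(C)C)CCC[C@H](O[Si](C)(C)C(C)(C)C)CCC[C@H](O[Si](C)(C)C(C)(C)C)CCC[C@H](O[Si](C)(C)C(C)(C)C)CCC[C@@H](O[Si](C)(C)C(C)(C)C)C[C@@H](O[Si](C)(C)C(C)(C)C)CCC/C(C)=C\C(=O)O1 | intermediate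
53 | CNP0126363.4, (2Z,7S,9R,13S,17R,21R,25S,27S,29S,33R,35R,36S)-7,9,13,17,21,25,27,29,33-nonahydroxy-3,36-dimethyltetracont-2-en-35-olide | CCCC[C@H](C)[C@H]1C[C@H](O)CCC[C@H](O)C[C@@H](O)C[C@@H](O)CCC[C@H](O)CCC[C@H](O)CCC[C@H](O)CCC[C@@H](O)C[C@@H](O)CCC/C(C)=C\C(=O)O1 | target

**Step count and risks**

Total step count: 42. Longest linear sequence: 29 steps (steps 12–31, 33–38, 40–42).

Steps most likely to fail:

1. Step 33. Silyl migration may start before 12 is consumed, which would scramble the order of the electrophiles and give a doubly west-alkylated dithiane. The hindered tertiary carbanion may also attack the large epoxide 34 slowly and be quenched by proton transfer. Fallback, setting out from 12 and returning at 41: the two bonds are made in separate anion steps without silyl migration. 2-Lithio-1,3-dithiane 36 (from 35 and n-BuLi) opens 12 at C18 to give the C5–C19 hydroxy dithiane F1. Silylation (TBSCl, imidazole) gives the 17-TBS ether F2. Deprotonation of F2 at C19 (t-BuLi, THF/HMPA, −78 °C) gives carbanion 40 directly, and alkylation with 34 rejoins the route at 41.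

2. Step 41. Oligomerisation may outrun closure of the 36-membered ring, the primary alkylborane may be lost by protodeboronation, and the base may eliminate HI from the iodoenoate. Fallback, setting out from 46 and returning at 52: the ring is closed at the ester bond instead of at C3–C4. Acid 48 is converted into methyl (Z)-3-iodobut-2-enoate F3 (MeI, K2CO3, DMF). Alkene 46 is hydroborated with 9-BBN-H and coupled intermolecularly with F3 (PdCl2(dppf), AsPh3, Cs2CO3) to give the C1–C40 hydroxy methyl ester F4. Saponification (LiOH, THF/MeOH/H2O) gives the seco acid F5, and Yamaguchi macrolactonisation at high dilution gives 52.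

3. Step 40. Acyl transfer to the hindered C35 hydroxyl may be slow, and during activation the iodoenoate may isomerise from Z to E or suffer addition–elimination by DMAP at the β-carbon. Fallback, setting out from 46 and returning at 50: 46 is acylated with but-2-ynoic acid 47 (DIC, DMAP), which cannot isomerise, to give the C35 but-2-ynoate F6. Anti-hydroiodination of the ynoate (NaI, AcOH, 60 °C) then installs iodine cis to the carbonyl and gives 50.

**Further compounds**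

F1 | step 33 | C5–C19 hydroxy dithiane, 17-OH (2-substituted 1,3-dithiane from 12) | C1(SCCCS1)C[C@H](O)CCC[C@H](O[Si](C)(C)C(C)(C)C)CCC[C@@H](O[Si](C)(C)C(C)(C)C)C[C@@H](O[Si](C)(C)C(C)(C)C)CCOCc1ccc(OC)cc1
F2 | step 33 | 17-TBS ether of F1 | C1(SCCCS1)C[C@H](O[Si](C)(C)C(C)(C)C)CCC[C@H](O[Si](C)(C)C(C)(C)C)CCC[C@@H](O[Si](C)(C)C(C)(C)C)C[C@@H](O[Si](C)(C)C(C)(C)C)CCOCc1ccc(OC)cc1
F3 | step 41 | methyl (Z)-3-iodobut-2-enoate | C/C(I)=C/C(=O)OC
F4 | step 41 | C1–C40 seco methyl ester, (2Z), 35-OH, nine OTBS | CCCC[C@H](C)[C@H](O)C[C@H](O[Si](C)(C)C(C)(C)C)CCC[C@H](O[Si](C)(C)C(C)(C)C)C[C@@H](O[Si](C)(C)C(C)(C)C)C[C@@H](O[Si](C)(C)C(C)(C)C)CCC[C@H](O[Si](C)(C)C(C)(C)C)CCC[C@H](O[Si](C)(C)C(C)(C)C)CCC[C@H](O[Si](C)(C)C(C)(C)C)CCC[C@@H](O[Si](C)(C)C(C)(C)C)C[C@@H](O[Si](C)(C)C(C)(C)C)CCC/C(C)=C\C(=O)OC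
F5 | step 41 | C1–C40 seco acid, (2Z), 35-OH, nine OTBS | CCCC[C@H](C)[C@H](O)C[C@H](O[Si](C)(C)C(C)(C)C)CCC[C@H](O[Si](C)(C)C(C)(C)C)C[C@@H](O[Si](C)(C)C(C)(C)C)C[C@@H](O[Si](C)(C)C(C)(C)C)CCC[C@H](O[Si](C)(C)C(C)(C)C)CCC[C@H](O[Si](C)(C)C(C)(C)C)CCC[C@H](O[Si](C)(C)C(C)(C)C)CCC[C@@H](O[Si](C)(C)C(C)(C)C)C[C@@H](O[Si](C)(C)C(C)(C)C)CCC/C(C)=C\C(=O)O
F6 | step 40 | C35 but-2-ynoate of 46 | CCCC[C@H](C)[C@H](OC(=O)C#CC)C[C@H](O[Si](C)(C)C(C)(C)C)CCC[C@H](O[Si](C)(C)C(C)(C)C)C[C@@H](O[Si](C)(C)C(C)(C)C)C[C@@H](O[Si](C)(C)C(C)(C)C)CCC[C@H](O[Si](C)(C)C(C)(C)C)CCC[C@H](O[Si](C)(C)C(C)(C)C)CCC[C@H](O[Si](C)(C)C(C)(C)C)CCC[C@@H](O[Si](C)(C)C(C)(C)C)C[C@@H](O[Si](C)(C)C(C)(C)C)CC=C
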